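**Retrosynthetic overview**
1. Target 21 comes from its penta-MOM ether 20 by acetal cleavage in the last step.
2. The dihydrobenzofuran ring and C3 of 20 come from an oxidative ring contraction of the 2,4-diaryl-2H-chromene 19: the ring A carbon shifts from C4 to C3 and the old C4 becomes the 3-aroyl carbonyl.
3. 19 comes from flavanone 13 by two-fold addition of one resorcinol-derived aryllithium (to the ring ketone and to a cinnamoyl Weinreb amide), then dehydration; both 2,4-dihydroxyphenyl ketone units enter here.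
4. 13 comes from (R)-6-bromoflavanone 11 by Heck coupling; 11 comes from 6-bromochromone 7 by asymmetric conjugate arylation, which sets C2.
5. Ring order: the benzene rings are bought (4-bromophenol twice, resorcinol); the pyranone ring is built first (Fries, enaminone cyclisation) and is contracted to the furan ring in step 9.

Assumption: acetic anhydride, DMF dimethyl acetal and N-methoxy-N-methylacrylamide supply skeletal carbons and are numbered as starting materials; (S)-t-BuPyOx is taken to give the 2R adduct, and its antipode is used if the sense turns out opposite.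

**Step 1**
Reactants: 1 4-bromophenol; 2 acetic anhydride
Product: 4 1-(5-bromo-2-hydroxyphenyl)ethan-1-one, via 4-bromophenyl acetate 3 (not isolated)
Conditions: Ac2O (1.1 equiv), H2SO4 (cat.), 60 °C; strip volatiles; AlCl3 (1.6 equiv), neat, 140 °C; ice/HCl
Reagents that add atoms: none
Why: O-acetylation followed by Fries rearrangement; the para position is blocked by bromine, so the acyl group moves to the ortho carbon.

**Step 2**
Reactants: 4 1-(5-bromo-2-hydroxyphenyl)ethan-1-one; 5 N,N-dimethylformamide dimethyl acetal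
Product: 7 6-bromo-4H-chromen-4-one, via enaminone 6 (not isolated)
Conditions: Me2NCH(OMe)2 (1.5 equiv), PhMe, 100 °C; concentrate; conc. HCl, CH2Cl2, 40 °C
Reagents that add atoms: none
Why: Enaminone condensation at the acetyl CH3, then acid-promoted addition–elimination of the phenol with loss of Me2NH (standard chromone synthesis).

**Step 3**
Reactants: 1 4-bromophenol
Product: 10 [4-(methoxymethoxy)phenyl]boronic acid, via MOM ether 8 (not isolated), via aryllithium 9 (not isolated)
Conditions: NaH (1.05 equiv), MOMCl (1.0 equiv), THF, 0 °C → rt; then n-BuLi (1.1 equiv), −78 °C; B(Oi-Pr)3 (1.3 equiv), −78 °C → rt; 1 M HCl to pH 5, 0 °C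
Reagents that add atoms: chloromethyl methyl ether (MOMCl), COCCl; triisopropyl borate, CC(C)OB(OC(C)C)OC(C)C; water, O
Why: Williamson-type MOM protection, bromine–lithium exchange, borate trapping and hydrolysis, telescoped because NaCl and the ether do not disturb the exchange.

**Step 4**
Reactants: 7 6-bromo-4H-chromen-4-one; 10 [4-(methoxymethoxy)phenyl]boronic acid
Product: 11 (2R)-6-bromo-2-[4-(methoxymethoxy)phenyl]-2,3-dihydro-4H-chromen-4-one
Conditions: Pd(OCOCF3)2 (5 mol%), (S)-t-BuPyOx (6 mol%), NH4PF6 (30 mol%), H2O (5 equiv), 10 (2 equiv), ClCH2CH2Cl, 60 °C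
Reagents that add atoms: none
Why: Palladium-catalysed asymmetric conjugate addition of an arylboronic acid (Hayashi–Miyaura type) in which the PyOx ligand selects the enone face and sets C2 as R; the catalyst stays divalent palladium, so the C–Br bond is untouched.

**Step 5**
Reactants: 11 (2R)-6-bromo-2-[4-(methoxymethoxy)phenyl]-2,3-dihydro-4H-chromen-4-one; 12 N-methoxy-N-methylprop-2-enamide
Product: 13 (2E)-N-methoxy-3-{(2R)-2-[4-(methoxymethoxy)phenyl]-4-oxo-3,4-dihydro-2H-chromen-6-yl}-N-methylprop-2-enamide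
Conditions: Pd(P(t-Bu)3)2 (3 mol%), Cy2NMe (1.2 equiv), 12 (1.3 equiv), dioxane, 50 °C
Reagents that add atoms: none
Why: Mizoroki–Heck reaction (zerovalent palladium inserts into C–Br, E-selective β-arylation of the acrylamide); the mild amine base at 50 °C is not expected to enolise the flavanone, so C2 should be preserved.

**Step 6**
Reactants: 14 resorcinol
Product: 15 1,3-bis(methoxymethoxy)benzene
Conditions: NaH (2.4 equiv), MOMCl (2.4 equiv), DMF, 0 °C → rt
Reagents that add atoms: chloromethyl methyl ether (MOMCl), COCCl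
Why: Two-fold Williamson-type O-alkylation of the diphenoxide.

**Step 7**
Reactants: 15 1,3-bis(methoxymethoxy)benzene
Product: 16 1-bromo-2,4-bis(methoxymethoxy)benzene
Conditions: NBS (1.02 equiv), MeCN, 0 °C → rt
Reagents that add atoms: N-bromosuccinimide, O=C1CCC(=O)N1Br
Why: Electrophilic aromatic bromination at the position para to one and ortho to the other alkoxy group; the position between the two ethers is hindered.

**Step 8**
Reactants: 13 (2E)-N-methoxy-3-{(2R)-2-[4-(methoxymethoxy)phenyl]-4-oxo-3,4-dihydro-2H-chromen-6-yl}-N-methylprop-2-enamide; 16 1-bromo-2,4-bis(methoxymethoxy)benzene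
Product: 19 (2E)-1-[2,4-bis(methoxymethoxy)phenyl]-3-{(2R)-4-[2,4-bis(methoxymethoxy)phenyl]-2-[4-(methoxymethoxy)phenyl]-2H-chromen-6-yl}prop-2-en-1-one, via aryllithium 17 (not isolated), via carbinol 18 (not isolated)
Conditions: 16 (3.0 equiv), n-BuLi (3.0 equiv), THF, −78 °C; add 13, −78 → −40 °C; AcOH quench; crude in PhMe, PPTS (10 mol%), 40 °C, dark
Reagents that add atoms: none
Why: Bromine–lithium exchange, then 1,2-addition to the flavanone ketone and Weinreb ketone synthesis at the amide in one operation (the chelated tetrahedral adduct protects the future enone), followed by acid-catalysed E1 dehydration of the doubly benzylic carbinol; C2 is not involved.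

**Step 9**
Reactants: 19 (2E)-1-[2,4-bis(methoxymethoxy)phenyl]-3-{(2R)-4-[2,4-bis(methoxymethoxy)phenyl]-2-[4-(methoxymethoxy)phenyl]-2H-chromen-6-yl}prop-2-en-1-one
Product: 20 (2E)-1-[2,4-bis(methoxymethoxy)phenyl]-3-{(2R,3R)-3-[2,4-bis(methoxymethoxy)benzoyl]-2-[4-(methoxymethoxy)phenyl]-2,3-dihydro-1-benzofuran-5-yl}prop-2-en-1-one
Conditions: PhI(OH)OTs (1.15 equiv), MeCN/H2O 20:1, −20 → 0 °C, dark; aq. NaHCO3
Reagents that add atoms: water, O (becomes the ketone oxygen); hydroxy(tosyloxy)iodobenzene (Koser's reagent, the oxidant and formal oxygen donor), OI(OS(=O)(=O)c1ccc(C)cc1)c1ccccc1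
Why: Proposed new method: a trivalent-iodine oxidative ring contraction applied to a 2,4-diaryl-2H-chromene, where PhI(OH)OTs adds to C3 of the electron-rich trisubstituted alkene anti to the C2 aryl group, water caps the doubly benzylic C4 cation, and in the conformer with the C3–I bond equatorial the anti-periplanar C4–C4a bond (ring A carbon, activated by the ortho ring oxygen) makes a 1,2-shift to C3 with inversion and loss of PhI, so the pyran ring contracts to the dihydrofuran and C4 collapses to the aryl ketone; the 4-aryl group is cis to the iodane and cannot migrate, C2 is untouched and stays R, C3 emerges trans to the C2 aryl (and, being enolisable, settles as trans in any case), and the electron-poor enone does not compete; closest known reaction type: trivalent-iodine or trivalent-thallium ring contraction of 1,2-dihydronaphthalenes to indanes and of flavanones to 2-aryl-2,3-dihydrobenzofuran-3-carboxylates.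

**Step 10**
Reactants: 20 (2E)-1-[2,4-bis(methoxymethoxy)phenyl]-3-{(2R,3R)-3-[2,4-bis(methoxymethoxy)benzoyl]-2-[4-(methoxymethoxy)phenyl]-2,3-dihydro-1-benzofuran-5-yl}prop-2-en-1-one
Product: 21 (2E)-1-(2,4-dihydroxyphenyl)-3-[(2R,3R)-3-(2,4-dihydroxybenzoyl)-2-(4-hydroxyphenyl)-2,3-dihydro-1-benzofuran-5-yl]prop-2-en-1-one
Conditions: HCl (1.25 M in MeOH), THF, 40 °C
Reagents that add atoms: none
Why: Acid-catalysed acetal exchange removes all five MOM groups as dimethoxymethane; no base is present, so the retro-oxa-Michael racemisation path is avoided, and the 2,3-trans isomer is the thermodynamic one.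

**Compound list**
1 | 4-bromophenol | Oc1ccc(Br)cc1 | starting material
2 | acetic anhydride | CC(=O)OC(C)=O | starting material
3 | 4-bromophenyl acetate | CC(=O)Oc1ccc(Br)cc1 | intermediate
4 | 1-(5-bromo-2-hydroxyphenyl)ethan-1-one | CC(=O)c1cc(Br)ccc1O | intermediate
5 | N,N-dimethylformamide dimethyl acetal | COC(OC)N(C)C | starting material
6 | (2E)-1-(5-bromo-2-hydroxyphenyl)-3-(dimethylamino)prop-2-en-1-one | CN(C)/C=C/C(=O)c1cc(Br)ccc1O | intermediate
7 | 6-bromo-4H-chromen-4-one | O=c1ccoc2ccc(Br)cc12 | intermediate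
8 | 1-bromo-4-(methoxymethoxy)benzene | COCOc1ccc(Br)cc1 | intermediate
9 | [4-(methoxymethoxy)phenyl]lithium | [Li]c1ccc(OCOC)cc1 | intermediate
10 | [4-(methoxymethoxy)phenyl]boronic acid | COCOc1ccc(B(O)O)cc1 | intermediate
11 | (2R)-6-bromo-2-[4-(methoxymethoxy)phenyl]-2,3-dihydro-4H-chromen-4-one | O=C1C[C@H](c2ccc(OCOC)cc2)Oc2ccc(Br)cc12 | intermediate
12 | N-methoxy-N-methylprop-2-enamide | C=CC(=O)N(C)OC | starting material
13 | (2E)-N-methoxy-3-{(2R)-2-[4-(methoxymethoxy)phenyl]-4-oxo-3,4-dihydro-2H-chromen-6-yl}-N-methylprop-2-enamide | CON(C)C(=O)/C=C/c1ccc2c(c1)C(=O)C[C@H](c1ccc(OCOC)cc1)O2 | intermediate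
14 | resorcinol (benzene-1,3-diol) | Oc1cccc(O)c1 | starting material
15 | 1,3-bis(methoxymethoxy)benzene | COCOc1cccc(OCOC)c1 | intermediate
16 | 1-bromo-2,4-bis(methoxymethoxy)benzene | COCOc1ccc(Br)c(OCOC)c1 | intermediate
17 | [2,4-bis(methoxymethoxy)phenyl]lithium | [Li]c1ccc(OCOC)cc1OCOC | intermediate
18 | (2E)-1-[2,4-bis(methoxymethoxy)phenyl]-3-{(2R)-4-[2,4-bis(methoxymethoxy)phenyl]-4-hydroxy-2-[4-(methoxymethoxy)phenyl]-3,4-dihydro-2H-chromen-6-yl}prop-2-en-1-one (C4 epimer mixture) | COCOc1ccc(C(=O)/C=C/c2ccc3c(c2)C(O)(c2ccc(OCOC)cc2OCOC)C[C@H](c2ccc(OCOC)cc2)O3)c(OCOC)c1 | intermediate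
19 | (2E)-1-[2,4-bis(methoxymethoxy)phenyl]-3-{(2R)-4-[2,4-bis(methoxymethoxy)phenyl]-2-[4-(methoxymethoxy)phenyl]-2H-chromen-6-yl}prop-2-en-1-one | COCOc1ccc(C(=O)/C=C/c2ccc3c(c2)C(c2ccc(OCOC)cc2OCOC)=C[C@H](c2ccc(OCOC)cc2)O3)c(OCOC)c1 | intermediate
20 | (2E)-1-[2,4-bis(methoxymethoxy)phenyl]-3-{(2R,3R)-3-[2,4-bis(methoxymethoxy)benzoyl]-2-[4-(methoxymethoxy)phenyl]-2,3-dihydro-1-benzofuran-5-yl}prop-2-en-1-one (2,3-trans) | COCOc1ccc(C(=O)/C=C/c2ccc3c(c2)[C@@H](C(=O)c2ccc(OCOC)cc2OCOC)[C@H](c2ccc(OCOC)cc2)O3)c(OCOC)c1 | intermediate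
21 | (2E)-1-(2,4-dihydroxyphenyl)-3-[(2R,3R)-3-(2,4-dihydroxybenzoyl)-2-(4-hydroxyphenyl)-2,3-dihydro-1-benzofuran-5-yl]prop-2-en-1-one | O=C(/C=C/c1ccc2c(c1)[C@@H](C(=O)c1ccc(O)cc1O)[C@H](c1ccc(O)cc1)O2)c1ccc(O)cc1O | target

**Step count**
Total: 10 steps. Longest linear sequence: 7 steps (1, 2, 4, 5, 8, 9, 10).

**Three steps most likely to fail**

Step 9 (the proposed ring contraction). The iodane adduct could instead lose the C2 hydrogen to give the achiral 2,4-diarylchromenylium salt, be intercepted by water to give a 3,4-diol, or attack the electron-rich arenes. The fallback uses known chemistry and moves the ring contraction to the ketone stage. It sets out from flavanone 11, which undergoes the established trivalent-iodine ring contraction of flavanones (PhI(OAc)2, cat. H2SO4, HC(OMe)3, rt; 1,2-shift of the ring A carbon through the enol ether) to give methyl (2R,3R)-5-bromo-2-[4-(methoxymethoxy)phenyl]-2,3-dihydro-1-benzofuran-3-carboxylate F1. Aminolysis with Me(MeO)NH·HCl/AlMe3 in CH2Cl2 gives the Weinreb amide (2R,3R)-5-bromo-N-methoxy-2-[4-(methoxymethoxy)phenyl]-N-methyl-2,3-dihydro-1-benzofuran-3-carboxamide F2. Heck coupling of F2 with 12 under the step 5 conditions gives the bis-Weinreb amide (2R,3R)-N-methoxy-5-{(1E)-3-[methoxy(methyl)amino]-3-oxoprop-1-en-1-yl}-2-[4-(methoxymethoxy)phenyl]-N-methyl-2,3-dihydro-1-benzofuran-3-carboxamide F3. Aryllithium 17 (from 16, 2.5 equiv, THF, −78 °C) converts both amides into the aryl ketones, and the route comes back at 20.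

Step 8 (double aryllithium addition and dehydration). Enolisation of the flavanone, incomplete reaction at one of the two carbonyl groups, or conjugate addition would lower the yield, and the 2H-chromene is light- and acid-sensitive. The fallback separates the two carbonyl additions and makes the enone by cross-coupling. It sets out from 11, 12 and 16. Aryllithium 17 is added to 12 to give the vinyl ketone 1-[2,4-bis(methoxymethoxy)phenyl]prop-2-en-1-one F4. Separately, 17 is added to the ketone of 11 at −78 °C to give (2R)-6-bromo-4-[2,4-bis(methoxymethoxy)phenyl]-2-[4-(methoxymethoxy)phenyl]-3,4-dihydro-2H-chromen-4-ol F5, which PPTS in toluene dehydrates to (2R)-6-bromo-4-[2,4-bis(methoxymethoxy)phenyl]-2-[4-(methoxymethoxy)phenyl]-2H-chromene F6. Heck coupling of F6 with F4 (Pd(P(t-Bu)3)2, Cy2NMe, dioxane, 50 °C) brings the route back at 19.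

Step 4 (asymmetric conjugate arylation). The electron-rich boronic acid may protodeboronate or homocouple, the bromide may not be fully tolerated, and the enantiomeric purity of the whole route is fixed here. The fallback builds the flavanone through a chalcone and resolves it. It sets out from 4 and aryllithium 9. Quenching 9 with DMF gives 4-(methoxymethoxy)benzaldehyde F7. Claisen–Schmidt condensation of F7 with 4 (KOH, EtOH) gives (2E)-1-(5-bromo-2-hydroxyphenyl)-3-[4-(methoxymethoxy)phenyl]prop-2-en-1-one F8, and oxa-Michael cyclisation (NaOAc, EtOH, reflux) gives racemic 6-bromo-2-[4-(methoxymethoxy)phenyl]-2,3-dihydro-4H-chromen-4-one F9. Kinetic resolution by asymmetric transfer hydrogenation (RuCl(p-cymene)[(S,S)-TsDPEN], HCO2H/Et3N, the catalyst antipode being the one that consumes the 2S ketone) reduces the unwanted enantiomer to (2S,4S)-6-bromo-2-[4-(methoxymethoxy)phenyl]-3,4-dihydro-2H-chromen-4-ol F10 and leaves the 2R ketone, so the route comes back at 11.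

**Further compounds**
F1 | step 9 | methyl (2R,3R)-5-bromo-2-[4-(methoxymethoxy)phenyl]-2,3-dihydro-1-benzofuran-3-carboxylate | Brc1ccc2c(c1)[C@@H](C(=O)OC)[C@H](c1ccc(OCOC)cc1)O2
F2 | step 9 | (2R,3R)-5-bromo-N-methoxy-2-[4-(methoxymethoxy)phenyl]-N-methyl-2,3-dihydro-1-benzofuran-3-carboxamide | Brc1ccc2c(c1)[C@@H](C(=O)N(C)OC)[C@H](c1ccc(OCOC)cc1)O2
F3 | step 9 | (2R,3R)-N-methoxy-5-{(1E)-3-[methoxy(methyl)amino]-3-oxoprop-1-en-1-yl}-2-[4-(methoxymethoxy)phenyl]-N-methyl-2,3-dihydro-1-benzofuran-3-carboxamide | CON(C)C(=O)/C=C/c1ccc2c(c1)[C@@H](C(=O)N(C)OC)[C@H](c1ccc(OCOC)cc1)O2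
F4 | step 8 | 1-[2,4-bis(methoxymethoxy)phenyl]prop-2-en-1-one | C=CC(=O)c1ccc(OCOC)cc1OCOC
F5 | step 8 | (2R)-6-bromo-4-[2,4-bis(methoxymethoxy)phenyl]-2-[4-(methoxymethoxy)phenyl]-3,4-dihydro-2H-chromen-4-ol (C4 epimer mixture) | OC1(c2ccc(OCOC)cc2OCOC)C[C@H](c2ccc(OCOC)cc2)Oc2ccc(Br)cc21
F6 | step 8 | (2R)-6-bromo-4-[2,4-bis(methoxymethoxy)phenyl]-2-[4-(methoxymethoxy)phenyl]-2H-chromene | COCOc1ccc(C2=C[C@H](c3ccc(OCOC)cc3)Oc3ccc(Br)cc32)c(OCOC)c1
F7 | step 4 | 4-(methoxymethoxy)benzaldehyde | COCOc1ccc(C=O)cc1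
F8 | step 4 | (2E)-1-(5-bromo-2-hydroxyphenyl)-3-[4-(methoxymethoxy)phenyl]prop-2-en-1-one | COCOc1ccc(/C=C/C(=O)c2cc(Br)ccc2O)cc1
F9 | step 4 | racemic 6-bromo-2-[4-(methoxymethoxy)phenyl]-2,3-dihydro-4H-chromen-4-one | O=C1CC(c2ccc(OCOC)cc2)Oc2ccc(Br)cc12
F10 | step 4 | (2S,4S)-6-bromo-2-[4-(methoxymethoxy)phenyl]-3,4-dihydro-2H-chromen-4-ol | O[C@H]1C[C@@H](c2ccc(OCOC)cc2)Oc2ccc(Br)cc21
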